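In the dawn flask E stands lower at its last reading than at its first, although Q keeps falling: Q and Z make E, E turns into J, which nobody reads, and two Q can also give G.

the same everywhere: Q 17 mM
- dawn: Z 25.5 mM; temperature 20 °C; the very flask that is asked about, followed so far
- winter: Z 38 mM; temperature 26 °C; run made earlier
- flask: Z 25.5 mM; temperature 20 °C; time 8.0 d

- dawn (time / d: E / %, Q / %): 1.25: 35.0, 40.0; 2.50: 29.3, 19.7; 4.00: 21.1, 10.4; 5.00: 18.9, 6.8; 6.00: 17.0, 3.6; 8.00: 15.8, 2.8
- winter (time / h: E / %, Q / %): 8.00: 38.6, 46.0; 15.0: 41.4, 27.4; 20.0: 39.7, 17.8; 30.0: 32.0, 8.1; 40.0: 27.7, 4.1

(each reading ± 0.5 percentage points)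

- north-west: at 8.0 d raise the temperature by 20 K, then wait 4.0 d
- south: at 8.0 d add Z, 100% of the amount charged, then wait 4.0 d
- south-east: change nothing and wait 4.0 d more
- south-west: at 8.0 d take out 90% of the E then present, then wait 4.0 d

- E, in percent of the Q first charged, at 8.0 d
- which option adds most E ("none" when 2 percentage points or less is all one gets) (north-west / south / south-east / south-west / none)
- E present, with what was taken out counted in, in percent of the Q first charged, after south
- E present, with what was taken out counted in, in percent of the Q first charged, after south-west

- in percentages every species weighs as the Q in it: one G counts as two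
- E taken out counts as made
- steps under discussion: 2 Q -> G; Q + Z -> E; E <-> J
- additions bring no volume worth counting

Test the inputs on south-west before reckoning it. Let the E left behind re-split with J at the dawn proportion, and count what Q remains into the pool. A shift of one standard deviation in the last Q reading moves the answer by 0.072 percentage points, which is negligible. Supposing a quarter of the charge sat in unread G moves it by 0.64 points. The same shift in the last E reading moves it by 0.82 points, so that reading is the one to know well.

Now the number. Define ρ as J over E once the forward and backward rates of E ⇌ J cancel, so that time drops out; this is the equilibrium constant. Counting G as nil, the last dawn readings give ρ = 5.15. My reckoning follows from it: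

- **Now:** the reading, 15.8%.
- **South or waiting:** the remaining Q adds 0.46 points of E, less than the margin, so E is about 16.3%.
- **South-west:** 28.2%, a gain of 12 points.
- **North-west:** the winter run has not relaxed at its last reading, since E is still falling, from 32.0% to 27.7%, so I extrapolate. Counting G as nil, E's share of what is no longer Q runs 48.3%, 34.8%, 28.9% over the last three winter readings, evenly spaced in time. Letting those steps keep shrinking in the same proportion gives an estimated share of 24.2% at 26 °C, so J over E is about 3.13, lower than ρ. That share is a gain of 8.4 points, less than south-west, but the rise of 20 K takes the flask well past winter's 26 °C. I expect ρ to be lower still there, and on that extrapolation I choose north-west.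

The forecast gives 15.7%, north-west, 15.4% and 26%, somewhat below my figures for south and south-west, arguing that “Removing E pulls J back”.

The flask gives 16.0% and north-west, with a gain of 26 points against 11 points for south-west; 15.2% after south and 27.1% after south-west.

    2 Q → G (k = 9.88 × 10⁻⁴ /M/min, Ea = 79.0 kJ/mol)
    Q + Z → E (k = 0.0259 /M/min, Ea = 74.0 kJ/mol)
    E ⇌ J (K = 5.42, k = 5.52 × 10⁻⁴ /min, Ea = 91.0 kJ/mol, ΔH = −55.0 kJ/mol)
    (constants at 20 °C)

J is the main reason E ends low: without the E ⇌ J step this flask holds 94.4% E at 8.0 d, not 16.0%. Put the flask's simulated state at 8.0 d through ρ and south-west gives 27.8%, against 27.1%. In the neighbour flask charged with 6.4 mM of Z, ρ splits its E and J into 5.86% of E, and that flask holds 6.34%.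

The readings were generated by integration for an exercise; scatter was added.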